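**Plan**

1. Retrosynthesis: the triene is cut at C3′=C4′ and C1′=C2′ (two Horner–Wadsworth–Emmons olefinations) back to a C7 methyl ketone; the C5–OH / C4=C15 pair is taken back to a C4=C5 tetrasubstituted alkene (ene reaction with singlet oxygen); ring A is then cut at C8–C9 and C6–C7, leaving but-3-en-2-one and a ring-B diene acid.
2. Enabling feature: in ring A, C9 and C6 are both CH2 groups carried by the adjacent, fully substituted ring-B carbons C10 and C5, and C5 is allylic to the exocyclic C4=C15. C6 can therefore be the terminus of an exocyclic 1,3-diene C15=C4–C5=C6 on ring B and C9 a primary radical (from C10–CH2–CO2H); together they are the four-carbon partner of a radical [4+2] annulation with C8/C7 of the enone.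
3. Forward order: ring B first (2-methylcyclohex-2-enone → allyl carbinol → bromo ketone with the C10 quaternary centre → diene acid), then ring A by the annulation, then C5–OH and the exocyclic methylene by the ene reaction, then the triene chain from the C7 acetyl group.
4. Stereochemistry: a titanium–BINOL allylation sets the carbinol; a stereospecific bromonium semipinacol shift (Br anti to the migrating allyl) passes it on to C10 and C1; C5 comes from attack of singlet oxygen anti to the axial C10 methyl; C7 from equatorial (thermodynamic) placement next to the ketone; both new side-chain alkenes are E from the olefinations.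

Key step: step 8

Numbering used in the text (eudesmane): ring B = C1(Br)–C2–C3–C4(=C15H2)–C5(OH)–C10(CH3); ring A = C5–C6–C7–C8–C9–C10; side chain C1′(CH3)=C2′–C3′=C4′–C5′(CH3)=C6′H2, attached to C7 through C1′.

Assumption: (R)-BINOL is taken to give the (1R)-carbinol 3 in step 1; if the titanium catalyst induces the opposite sense, (S)-BINOL is used.

**Route**

Step 1
Reactants: 1 2-methylcyclohex-2-en-1-one; 2 tetraallylstannane, Sn(CH2CH=CH2)4
Product: 3 (1R)-2-methyl-1-(prop-2-en-1-yl)cyclohex-2-en-1-ol
Conditions: Ti(OiPr)4 (30 mol%), (R)-BINOL (30 mol%), i-PrOH (20 equiv), CH2Cl2, rt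
Reagents that add atoms: none
Why: Titanium–BINOL-catalysed enantioselective allylation of a ketone with an allylstannane should add 1,2 to the cyclic enone, the chiral titanium BINOLate telling the sp2 α-carbon (bearing methyl) from the α′-CH2 side and so setting the carbinol centre.

Step 2
Reactants: 3 (1R)-2-methyl-1-(prop-2-en-1-yl)cyclohex-2-en-1-ol
Product: 4 (2R,3R)-3-bromo-2-methyl-2-(prop-2-en-1-yl)cyclohexan-1-one
Conditions: NBS (1.05 equiv), (PhO)2P(O)OH (10 mol%), CH2Cl2, −40 → 0 °C, dark
Reagents that add atoms: N-bromosuccinimide, O=C1CCC(=O)N1Br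
Why: Bromonium-induced semipinacol rearrangement of an allylic alcohol: Br+ is taken up at C1 of the more nucleophilic trisubstituted ring alkene on the face opposite the allyl group, and the allyl group shifts from C5 to C10 antiperiplanar to the breaking C–Br+ bond as the carbinol collapses to the ketone, so the quaternary centre and the C–Br centre arise together with Br trans to allyl (cis to methyl).

Step 3
Reactants: 4 (2R,3R)-3-bromo-2-methyl-2-(prop-2-en-1-yl)cyclohexan-1-one
Product: 6 methyl 2-[(1R,2R)-2-bromo-1-methyl-6-oxocyclohexyl]acetate, via aldehyde 5 (not isolated)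
Conditions: O3, 2.5 M NaOH in MeOH, CH2Cl2, −78 °C
Reagents that add atoms: ozone, [O-][O+]=O; methanol, CO
Why: Ozonolysis in methanolic NaOH should turn the terminal alkene directly into the methyl ester (aldehyde 5 is trapped as its hemiacetal alkoxide and oxidised by ozone), and the ketone cannot undergo retro-aldol cleavage or E1cB loss of bromide because C10 carries no hydrogen.

Step 4
Reactants: 6 methyl 2-[(1R,2R)-2-bromo-1-methyl-6-oxocyclohexyl]acetate
Product: 7 methyl 2-[(1R,6R)-6-bromo-1-methyl-3-methylidene-2-oxocyclohexyl]acetate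
Conditions: (CH2O)n, N-methylanilinium trifluoroacetate, THF, reflux
Reagents that add atoms: formaldehyde (as paraformaldehyde), C=O
Why: α-Methylenation of a ketone by Mannich condensation–elimination with formaldehyde and a secondary ammonium salt should occur at C4, the only enolisable α-carbon of the ketone (C10 is quaternary), and creates no stereocentre.

Step 5
Reactants: 7 methyl 2-[(1R,6R)-6-bromo-1-methyl-3-methylidene-2-oxocyclohexyl]acetate
Product: 8 methyl 2-[(1R,6R)-6-bromo-1-methyl-2,3-dimethylidenecyclohexyl]acetate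
Conditions: Zn, CH2Br2, TiCl4, THF (pre-formed reagent); then 7, CH2Cl2, 0 °C → rt
Reagents that add atoms: dibromomethane, BrCBr
Why: Takai–Lombardo methylenation is non-basic and selective for ketones over esters, so the hindered cross-conjugated ketone should give the exocyclic 1,3-diene by 1,2-addition without conjugate addition, ester attack or elimination of the secondary bromide.

Step 6
Reactants: 8 methyl 2-[(1R,6R)-6-bromo-1-methyl-2,3-dimethylidenecyclohexyl]acetate
Product: 9 2-[(1R,6R)-6-bromo-1-methyl-2,3-dimethylidenecyclohexyl]acetic acid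
Conditions: LiOH·H2O, THF/MeOH/H2O, rt; then 1 M HCl to pH 3
Reagents that add atoms: lithium hydroxide, [Li+].[OH-]
Why: Saponification of the unhindered methyl ester at room temperature should leave the neopentyl-type secondary bromide and the diene untouched.

Step 7
Reactants: 9 2-[(1R,6R)-6-bromo-1-methyl-2,3-dimethylidenecyclohexyl]acetic acid
Product: 10 1,3-dioxo-1,3-dihydro-2H-isoindol-2-yl 2-[(1R,6R)-6-bromo-1-methyl-2,3-dimethylidenecyclohexyl]acetate
Conditions: N-hydroxyphthalimide, N,N′-diisopropylcarbodiimide, DMAP (10 mol%), CH2Cl2, 0 °C → rt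
Reagents that add atoms: N-hydroxyphthalimide, O=C1N(O)C(=O)c2ccccc12
Why: Carbodiimide (Steglich-type) esterification should give the redox-active ester under neutral conditions that do not touch the acid-sensitive diene.

Step 8
Reactants: 10 1,3-dioxo-1,3-dihydro-2H-isoindol-2-yl 2-[(1R,6R)-6-bromo-1-methyl-2,3-dimethylidenecyclohexyl]acetate; 11 but-3-en-2-one
Product: 15 1-[(2R,4aR,5R)-5-bromo-4a,8-dimethyl-1,2,3,4,4a,5,6,7-octahydronaphthalen-2-yl]ethan-1-one, via primary alkyl radical 12 (not isolated), via α-acyl radical 13 (not isolated), via allyl radical 14 (not isolated)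
Conditions: Ru(bpy)3Cl2·6H2O (1 mol%), Hantzsch ester (1.5 equiv), i-Pr2NEt (1 equiv), 11 (3 equiv), degassed CH2Cl2 (0.05 M), blue LEDs, rt; then DBU (0.2 equiv), rt
Reagents that add atoms: none
Why: Photoexcited Ru(bpy)3Cl2 is reduced by the Hantzsch ester to monovalent ruthenium, which transfers an electron to 10; loss of phthalimide anion and CO2 gives the primary radical 12 at C9, which adds to the CH2 terminus of 11 (Giese addition, C8–C9 bond), and the electrophilic α-acyl radical 13 closes onto C6, the near terminus of the electron-rich exocyclic diene (C6–C7 bond), to give allyl radical 14, which takes a hydrogen atom from the Hantzsch ester or its radical cation at the unhindered C15. The closest known reaction types are the reductive decarboxylative Giese addition of N-acyloxyphthalimides and Bu3SnH or atom-transfer radical annulations in which an α-carbonyl radical cyclises 6-endo onto a 1,1-disubstituted alkene. Ring A closes in the 6-endo-trig mode, because 5-exo attack at the fully substituted C5 would give a primary radical whereas 6-endo attack gives a tertiary allylic one. C7 is the only new stereocentre: the chair-like transition state should place the acetyl group equatorial (cis to the C10 methyl), and since C7 is α to the ketone the DBU treatment converts any axial epimer into the same isomer; C4 and C5 end as sp2 carbons, so no ring-fusion centre is at stake here. The step needs 12 to add to 11 before it is quenched (excess 11, slow hydrogen donor), 13 to cyclise before it is reduced (diene acceptor, matched polarity), hydrogen delivery at C15 and not C5 (sterics and formation of the tetrasubstituted alkene) and no thermal Diels–Alder reaction of the diene with 11 (room temperature, dilution, short irradiation); the secondary bromide should not be reduced at the potential of monovalent ruthenium.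

Step 9
Reactants: 15 1-[(2R,4aR,5R)-5-bromo-4a,8-dimethyl-1,2,3,4,4a,5,6,7-octahydronaphthalen-2-yl]ethan-1-one
Product: 17 1-[(2R,4aR,5R,8aR)-5-bromo-8a-hydroxy-4a-methyl-8-methylidenedecahydronaphthalen-2-yl]ethan-1-one, via hydroperoxide 16 (not isolated)
Conditions: O2, tetraphenylporphyrin (cat.), visible light, CH2Cl2, −20 °C; then PPh3, rt
Reagents that add atoms: dioxygen, O=O
Why: Schenck ene reaction of singlet oxygen with the tetrasubstituted C4=C5 alkene, then phosphine reduction of hydroperoxide 16: oxygen should add to C5 from the α face, anti to the axial C10 methyl, with abstraction of a hydrogen of the C15 methyl group (the α hydrogen at C6 is equatorial, which disfavours the alternative attack at C4), setting the trans ring fusion and the exocyclic methylene in one operation.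

Step 10
Reactants: 17 1-[(2R,4aR,5R,8aR)-5-bromo-8a-hydroxy-4a-methyl-8-methylidenedecahydronaphthalen-2-yl]ethan-1-one; 18 diethyl {2-[methoxy(methyl)amino]-2-oxoethyl}phosphonate
Product: 19 (2E)-3-[(2R,4aR,5R,8aR)-5-bromo-8a-hydroxy-4a-methyl-8-methylidenedecahydronaphthalen-2-yl]-N-methoxy-N-methylbut-2-enamide
Conditions: NaH (3 equiv), 18 (2 equiv), THF, 0 °C → reflux
Reagents that add atoms: none
Why: Horner–Wadsworth–Emmons olefination of the α-branched methyl ketone with a stabilised phosphonate anion should be E-selective because the large ring substituent avoids the amide group in the oxaphosphetane; excess NaH carries the tertiary alcohol as its alkoxide and C7 stays equatorial.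

Step 11
Reactants: 19 (2E)-3-[(2R,4aR,5R,8aR)-5-bromo-8a-hydroxy-4a-methyl-8-methylidenedecahydronaphthalen-2-yl]-N-methoxy-N-methylbut-2-enamide
Product: 20 (2E)-3-[(2R,4aR,5R,8aR)-5-bromo-8a-hydroxy-4a-methyl-8-methylidenedecahydronaphthalen-2-yl]but-2-enal
Conditions: i-Bu2AlH (2.5 equiv), THF, −78 °C; aq. potassium sodium tartrate
Reagents that add atoms: none
Why: Partial reduction of an N-methoxy-N-methylamide with i-Bu2AlH should stop at the chelated tetrahedral aluminate, which releases the enal on work-up without 1,4-reduction or loss of the E geometry.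

Step 12
Reactants: 20 (2E)-3-[(2R,4aR,5R,8aR)-5-bromo-8a-hydroxy-4a-methyl-8-methylidenedecahydronaphthalen-2-yl]but-2-enal; 21 diethyl (2-methylprop-2-en-1-yl)phosphonate
Product: 22 (1R,4aR,6R,8aR)-1-bromo-8a-methyl-4-methylidene-6-[(2E,4E)-6-methylhepta-2,4,6-trien-2-yl]octahydronaphthalen-4a(2H)-ol
Conditions: 21 (2.5 equiv), n-BuLi (2.4 equiv), THF, −78 °C; then 20, −78 °C → rt
Reagents that add atoms: none
Why: Horner–Wadsworth–Emmons olefination with the lithiated allylic phosphonate (α-attack, then loss of phosphate on warming) should form C3′=C4′ with E geometry and complete the 2-methyl-1,3-diene terminus, the tertiary alcohol riding as its lithium alkoxide.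

**Compound list**

1 | 2-methylcyclohex-2-en-1-one | CC1=CCCCC1=O | starting material
2 | tetraallylstannane | C=CC[Sn](CC=C)(CC=C)CC=C | starting material
3 | (1R)-2-methyl-1-(prop-2-en-1-yl)cyclohex-2-en-1-ol | C=CC[C@@]1(O)C(C)=CCCC1 | intermediate
4 | (2R,3R)-3-bromo-2-methyl-2-(prop-2-en-1-yl)cyclohexan-1-one | C=CC[C@@]1(C)[C@H](Br)CCCC1=O | intermediate
5 | 2-[(1R,2R)-2-bromo-1-methyl-6-oxocyclohexyl]acetaldehyde | O=CC[C@@]1(C)[C@H](Br)CCCC1=O | intermediate (not isolated)
6 | methyl 2-[(1R,2R)-2-bromo-1-methyl-6-oxocyclohexyl]acetate | COC(=O)C[C@@]1(C)[C@H](Br)CCCC1=O | intermediate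
7 | methyl 2-[(1R,6R)-6-bromo-1-methyl-3-methylidene-2-oxocyclohexyl]acetate | COC(=O)C[C@@]1(C)[C@H](Br)CCC(=C)C1=O | intermediate
8 | methyl 2-[(1R,6R)-6-bromo-1-methyl-2,3-dimethylidenecyclohexyl]acetate | COC(=O)C[C@@]1(C)[C@H](Br)CCC(=C)C1=C | intermediate
9 | 2-[(1R,6R)-6-bromo-1-methyl-2,3-dimethylidenecyclohexyl]acetic acid | OC(=O)C[C@@]1(C)[C@H](Br)CCC(=C)C1=C | intermediate
10 | 1,3-dioxo-1,3-dihydro-2H-isoindol-2-yl 2-[(1R,6R)-6-bromo-1-methyl-2,3-dimethylidenecyclohexyl]acetate | O=C(C[C@@]1(C)[C@H](Br)CCC(=C)C1=C)ON1C(=O)c2ccccc2C1=O | intermediate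
11 | but-3-en-2-one (methyl vinyl ketone) | CC(=O)C=C | starting material
12 | primary alkyl radical at C9: (6-bromo-1-methyl-2,3-dimethylidenecyclohexyl)methyl radical, ring configuration as in 10 | [CH2][C@@]1(C)[C@H](Br)CCC(=C)C1=C | intermediate (not isolated)
13 | α-acyl radical at C7: 5-(6-bromo-1-methyl-2,3-dimethylidenecyclohexyl)-2-oxopentan-3-yl radical, ring configuration as in 10 | CC(=O)[CH]CC[C@@]1(C)[C@H](Br)CCC(=C)C1=C | intermediate (not isolated)
14 | allyl radical (C5/C15) of the closed bicycle, drawn with the radical at C5 | CC(=O)[C@@H]1CC[C@@]2(C)[C@H](Br)CCC(=C)[C]2C1 | intermediate (not isolated)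
15 | 1-[(2R,4aR,5R)-5-bromo-4a,8-dimethyl-1,2,3,4,4a,5,6,7-octahydronaphthalen-2-yl]ethan-1-one | CC(=O)[C@@H]1CC[C@@]2(C)[C@H](Br)CCC(C)=C2C1 | intermediate
16 | 1-[(2R,4aR,5R,8aR)-5-bromo-8a-hydroperoxy-4a-methyl-8-methylidenedecahydronaphthalen-2-yl]ethan-1-one | CC(=O)[C@@H]1CC[C@@]2(C)[C@H](Br)CCC(=C)[C@]2(OO)C1 | intermediate (not isolated)
17 | 1-[(2R,4aR,5R,8aR)-5-bromo-8a-hydroxy-4a-methyl-8-methylidenedecahydronaphthalen-2-yl]ethan-1-one | CC(=O)[C@@H]1CC[C@@]2(C)[C@H](Br)CCC(=C)[C@]2(O)C1 | intermediate
18 | diethyl {2-[methoxy(methyl)amino]-2-oxoethyl}phosphonate | CCOP(=O)(CC(=O)N(C)OC)OCC | starting material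
19 | (2E)-3-[(2R,4aR,5R,8aR)-5-bromo-8a-hydroxy-4a-methyl-8-methylidenedecahydronaphthalen-2-yl]-N-methoxy-N-methylbut-2-enamide | CON(C)C(=O)/C=C(\C)[C@@H]1CC[C@@]2(C)[C@H](Br)CCC(=C)[C@]2(O)C1 | intermediate
20 | (2E)-3-[(2R,4aR,5R,8aR)-5-bromo-8a-hydroxy-4a-methyl-8-methylidenedecahydronaphthalen-2-yl]but-2-enal | O=C/C=C(\C)[C@@H]1CC[C@@]2(C)[C@H](Br)CCC(=C)[C@]2(O)C1 | intermediate
21 | diethyl (2-methylprop-2-en-1-yl)phosphonate | CCOP(=O)(CC(C)=C)OCC | starting material
22 | (1R,4aR,6R,8aR)-1-bromo-8a-methyl-4-methylidene-6-[(2E,4E)-6-methylhepta-2,4,6-trien-2-yl]octahydronaphthalen-4a(2H)-ol | C=C(C)/C=C/C=C(\C)[C@@H]1CC[C@@]2(C)[C@H](Br)CCC(=C)[C@]2(O)C1 | target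

Total step count: 12. Longest linear sequence: 12 steps (2, 11, 18 and 21 are purchased).

**Steps most likely to fail, with fallbacks**

Step 8. The α-acyl radical may be reduced or hydrogen-quenched before it closes the ring, the radicals may telomerise with 11, or the diene may undergo thermal cycloaddition with 11. The fallback closes ring A by an ionic sequence; it sets out from 8 and comes back at 15. Ester 8 is reduced with i-Bu2AlH (CH2Cl2, −78 °C) to 2-[(1R,6R)-6-bromo-1-methyl-2,3-dimethylidenecyclohexyl]acetaldehyde F1, whose carbonyl carbon becomes C8. Wittig olefination with Ph3P=CHC(O)CH3 (toluene, 80 °C) should give (3E)-5-[(1R,6R)-6-bromo-1-methyl-2,3-dimethylidenecyclohexyl]pent-3-en-2-one F2. RhCl(PPh3)3-catalysed 1,4-hydrosilylation with Et3SiH should give the triethylsilyl enol ether {[(2Z)-5-[(1R,6R)-6-bromo-1-methyl-2,3-dimethylidenecyclohexyl]pent-2-en-2-yl]oxy}(triethyl)silane F3, which fixes the nucleophilic carbon at C7. Catalytic HNTf2 (CH2Cl2, −78 °C) then protonates the diene at C15, and the tertiary allyl cation is captured at C6 by C7 of the enol ether (six-membered ring; the alternatives are eight-membered) to give 15 after loss of the silyl group.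

Step 2. The allyl group may migrate too slowly, so that bromo-epoxide formation through the hydroxyl group or bromination of the terminal alkene wins. The fallback replaces steps 1 and 2 by desymmetrisation and substitution; it sets out from 1 and comes back at 4. Enone 1 is oxidised at its β-carbon (Na2PdCl4 cat., t-BuOOH, aq. AcOH, 50 °C, Wacker-type oxidation) to 2-methylcyclohexane-1,3-dione F4, which can also simply be bought. C-Allylation (allyl bromide, 1 M NaOH) gives 2-methyl-2-(prop-2-en-1-yl)cyclohexane-1,3-dione F5. Reduction with baker's yeast (sucrose, water, 30 °C) should desymmetrise it to (2S,3S)-3-hydroxy-2-methyl-2-(prop-2-en-1-yl)cyclohexan-1-one F6, with the hydroxyl cis to allyl. An Appel reaction (CBr4, PPh3, toluene, 60 °C) with inversion at the carbinol carbon should then give 4; the flanking ketone disfavours ionisation and rearrangement.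

Step 9. Hydrogen abstraction in the ene reaction may be poorly regioselective (from C3–H to give the endocyclic alkene, or oxygen attack at C4). The fallback sets out from 15 and comes back at 17. Epoxidation with mCPBA (NaHCO3, CH2Cl2, 0 °C) from the α face, anti to the C10 methyl, should give 1-[(2R,4aR,5R,8R,8aS)-5-bromo-8,8a-epoxy-4a,8-dimethyldecahydronaphthalen-2-yl]ethan-1-one F7. Diethylaluminium 2,2,6,6-tetramethylpiperidide (from Et2AlCl and the lithium amide, excess, benzene, 0 °C → rt; the ketone rides as its aluminium enolate) then removes a proton from the C4 methyl group through a syn cyclic transition state, which breaks the C4–O bond and leaves the oxygen on C5 as in 17.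

**Further compounds**

F1 | step 8 | 2-[(1R,6R)-6-bromo-1-methyl-2,3-dimethylidenecyclohexyl]acetaldehyde | O=CC[C@@]1(C)[C@H](Br)CCC(=C)C1=C
F2 | step 8 | (3E)-5-[(1R,6R)-6-bromo-1-methyl-2,3-dimethylidenecyclohexyl]pent-3-en-2-one | CC(=O)/C=C/C[C@@]1(C)[C@H](Br)CCC(=C)C1=C
F3 | step 8 | {[(2Z)-5-[(1R,6R)-6-bromo-1-methyl-2,3-dimethylidenecyclohexyl]pent-2-en-2-yl]oxy}(triethyl)silane | CC[Si](CC)(CC)O/C(C)=C\CC[C@@]1(C)[C@H](Br)CCC(=C)C1=C
F4 | step 2 | 2-methylcyclohexane-1,3-dione | CC1C(=O)CCCC1=O
F5 | step 2 | 2-methyl-2-(prop-2-en-1-yl)cyclohexane-1,3-dione | C=CCC1(C)C(=O)CCCC1=O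
F6 | step 2 | (2S,3S)-3-hydroxy-2-methyl-2-(prop-2-en-1-yl)cyclohexan-1-one | C=CC[C@@]1(C)[C@@H](O)CCCC1=O
F7 | step 9 | 1-[(2R,4aR,5R,8R,8aS)-5-bromo-8,8a-epoxy-4a,8-dimethyldecahydronaphthalen-2-yl]ethan-1-one | CC(=O)[C@@H]1CC[C@@]2(C)[C@H](Br)CC[C@@]3(C)O[C@@]23C1
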